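**Remarks on the chemistry (assumptions)**

- Ring A is the methoxylated aroyl ring (C1 acyl, C2 OH, C4 OMe, C5 O‑aryl). Ring B is the second aroyl ring (C1' acyl, C2' OH, C4' O‑aryl). The two 4‑hydroxyphenyl rings are called the outer rings.
- The target, the precursor and the product of the key step were checked atom by atom against the target SMILES. The oxygenation sites (C2, para to the ether oxygen on ring A; C2' on ring B) and the ether position are consistent, so no structure needed correcting.
- The precursor design is changed in its protecting groups only. The outer phenols are masked in the flask as trifluoroacetates by the anhydride of the oxygenation medium, in place of isolated acetates. An aryl acetate would be expected to exchange partly with hot CF3CO2H/(CF3CO)2O, and separate protection and deprotection would cost two steps.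

## Structural features

The target is a bichalcone: two (E)‑1,3‑diarylprop‑2‑en‑1‑ones joined by a diaryl ether between C5 of ring A and C4' of ring B. Ring A carries the acyl group at C1, a hydroxyl at C2, a methoxy group at C4 and the aryloxy group at C5. Ring B carries the acyl group at C1', a hydroxyl at C2' and the ether oxygen at C4'. Each enone ends in a 4‑hydroxyphenyl ring. There is no stereocentre; the only stereochemical elements are the two E alkenes, which are the thermodynamic isomers. The fragile groups are the two 2'‑hydroxychalcone units (they close to flavanones in acid or base and are Michael acceptors), the four oxidisable phenols, and the aryl vinyl ketones (liable to acid‑induced ring closure on heating). The real difficulty is an unsymmetrical diaryl ether between two differently oxygenated rings, with four free phenols and one methyl ether placed without a long protecting‑group sequence. The feature used here is that the C2 hydroxyl of ring A and the C2' hydroxyl of ring B each sit ortho to a ketone carbonyl that can steer a metal onto exactly those C–H bonds. With these two oxygens removed, both aroyl rings become plain acetophenone‑derived units whose ether linkage is a simple fluoride displacement.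

## Logic of the disconnections

**8 from 7.** The four phenolic O–C(acyl) bonds are cut. Every phenol of 8 is sensitive to trivalent iodine, and the ortho‑hydroxy enones can cyclise in hot acid, so 8 should be released only in a cold hydrolysis at the very end. The skeleton is unchanged, but 7 is the form in which the oxygenation medium delivers it, so no separate deprotection step is needed. The demand is that acid is stripped before water is added and that the hydrolysis is buffered and cold.

**7 from 6.** The C2–O bond of ring A and the C2'–O bond of ring B are cut. Each lies ortho to a ketone that can direct metalation. The gain is large: 6 has no oxygen ortho to either ketone, so its diaryl ether no longer requires differentiated polyphenols. The forward step must choose C2–H over C6–H on ring A, arene C–H over the enone β C–H, and leave both alkenes and the electron‑rich ring A untouched through two turnovers per molecule.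

**6 from 5.** The two O–C(acyl) bonds on the outer rings are cut. An electron‑withdrawing acyl mask is needed there, and the trifluoroacetyl group is the one that the medium installs by itself. The gain is that the isolable precursor 5 is the free bis‑phenol, with no protection or deprotection step. The demand is complete acylation by excess anhydride before any oxidant is present.

**5 from 3 and 4.** The two Cα=Cβ bonds are cut (retro‑aldol condensation). This removes both enones and both outer rings at once and leaves a diketone plus two equivalents of a commercial aldehyde. The forward step must run to double condensation with E geometry. Because 4 is a free phenol, which is a poor electrophile as its phenoxide, acid catalysis is required.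

**3 from 1 and 2.** The C4'–O bond of the diaryl ether is cut. The ring B carbon is para to an acetyl group, so it can be the electrophile in a nucleophilic aromatic substitution. Both partners are commercial acetophenones. The phenoxide of 1 must displace fluoride faster than either methyl ketone undergoes base‑induced self‑condensation.

## Other disconnections considered

**Alternative 1:** Ring B by cycloaddition.
- Cut: C5'–C6' and C1'–C2' of ring B, leading back to the vinylketene acetal diene A2 (Brassard type, carrying the ring A aryloxy group at C3) and the cross‑conjugated ynone A3.
- Forward key step: the nucleophilic CH2 terminus of A2 adds to the alkyne terminus of A3 and the acetal carbon to the acyl‑bearing carbon. Elimination of the acetal methoxy group aromatises the ring, and desilylation of the new ring oxygen gives A1.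
- In favour: the 2'‑hydroxy/4'‑aryloxy pattern of ring B is written into the diene. No oxidant is used. The ether oxygen is attached to a non‑aromatic carbon, so no aryl substitution is needed.
- Against: A3 offers two dienophilic π bonds and is a Michael acceptor for the ketene acetal. A2 is hydrolytically labile. Most importantly, A1 still lacks the entire acyl chain of ring A, so desilylation, ortho‑acylation of ring A beside an enone and a second phenol, a second aldol condensation and deprotection must follow.
- Comparison: on ring B regiochemistry it is the equal of the chosen plan, since ring B has two equivalent ortho sites there. It is better in that no alkene ever meets an oxidant and the pericyclic step is of a known type. It is worse on structure, because only one of the two hydroxy‑ketone pairs is solved, and clearly worse on step economy: by estimate ten or more steps against three.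

**Alternative 2:** Ring A by Dötz benzannulation.
- Cut: C5–C6, C1–C2 and C2–C3 of ring A, leading back to the chromium aryloxy(1‑methoxyvinyl)carbene A5, which already carries the complete ring B chalcone, and the terminal enyne A6.
- Forward key step: A5, A6 and one carbonyl ligand combine to give A4.
- In favour: the benzannulation by its nature places the new hydroxyl para to the carbene oxygen. This is exactly the C2–OH/C5–OAr relationship. The alkyne substituent goes ortho to that hydroxyl (C1) and the methoxyvinyl unit delivers C4–OMe. The whole 1,2,4,5 pattern of ring A is therefore programmed and the C2 versus C6 question never arises. On this point it is better than the chosen plan.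
- Against: chromium is stoichiometric. Aryloxycarbene complexes are more labile than alkoxy ones. A5 must tolerate a free chelated phenol and an enone that such carbenes can cyclopropanate on heating. The electron‑rich methoxyvinyl carbene invites non‑benzannulated products. A4 is a hydroquinone mono‑ether that oxidative removal of the Cr(CO)3 fragment could take on to a quinone. The side chain arrives as a racemic silyl carbinol, so desilylation, allylic oxidation and acetal removal remain.
- Comparison: the reaction class is known, but the carbene is unusually functionalised, which makes the mechanistic risk comparable. Step economy is far worse, roughly a dozen steps with a stoichiometric metal. The chosen plan is much shorter but stakes more on selectivity.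

**Alternative 3:** Double hydroacylation.
- Cut: both carbonyl carbon–Cα bonds, leading back to the bis‑salicylaldehyde A8 and two molecules of the arylalkyne A9.
- Forward key step: with [RhCl(cod)]2, dppf and Na2CO3, phenoxide‑bound monovalent rhodium inserts into each aldehyde C–H bond to give a chelated acyl hydride of trivalent rhodium. Syn addition across the alkyne and reductive elimination give A7.
- In favour: it uses the same ortho‑hydroxy carbonyl chelate as the chosen plan, but in a redox‑neutral way, so neither phenols nor alkenes are exposed to an oxidant. It is atom‑economic and sets the E geometry by syn addition. Hydroacylation of alkynes by salicylaldehydes is an established substrate class, which is better precedent than the chosen key step has.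
- Against: a terminal arylalkyne can insert in either sense (linear E enone or branched 2‑aryl enone), and this must go the right way twice. Alkyne oligomerisation competes. Base and metal can close the ortho‑hydroxy enone. The burden moves into A8, which already holds both ortho hydroxyls and so needs oxygenated, selectively protected partners for its ether bond.
- Comparison: it is equal in bonds made in the key step (two) and comparable in regiochemical risk. It is better on redox chemoselectivity and precedent. It is worse on access to the substrates and on step count, about seven steps by estimate.

Key step: step 3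

## Route

Step 1
Reactants: 1 3'-hydroxy-4'-methoxyacetophenone; 2 4'-fluoroacetophenone
Product: 3 1-[3-(4-acetylphenoxy)-4-methoxyphenyl]ethanone
Conditions: K2CO3 (1.5 equiv), DMSO, 120 °C, N2
Reagents that add atoms: none
Why: Nucleophilic aromatic substitution (addition–elimination): the para‑acetyl group stabilises the Meisenheimer intermediate and fluoride is the best leaving group for this mechanism; only one phenol is present, so the ether can form only at the oxygen meta to the acetyl group of 1.

Step 2
Reactants: 3 1-[3-(4-acetylphenoxy)-4-methoxyphenyl]ethanone; 4 4-hydroxybenzaldehyde (2.4 equiv)
Product: 5 (2E)-3-(4-hydroxyphenyl)-1-[3-[4-[(2E)-3-(4-hydroxyphenyl)prop-2-enoyl]phenoxy]-4-methoxyphenyl]prop-2-en-1-one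
Conditions: dry HCl (sat.), EtOH, 0 °C to rt
Reagents that add atoms: none
Why: Double acid‑catalysed Claisen–Schmidt (crossed aldol) condensation; acid is used because the free phenol of 4 would be deprotonated by base and the aldehyde deactivated, while the protonated aldehyde stays electrophilic. Dehydration of each benzylic aldol is fast in acid and gives the conjugated E enone as the thermodynamic isomer; neither 3 nor the product has a group that acid can cyclise.

Step 3
Reactants: 5 (2E)-3-(4-hydroxyphenyl)-1-[3-[4-[(2E)-3-(4-hydroxyphenyl)prop-2-enoyl]phenoxy]-4-methoxyphenyl]prop-2-en-1-one
Product: 8 target, via dideoxy bichalcone bis(trifluoroacetate) 6 (not isolated), via the target's tetrakis(trifluoroacetate) 7 (not isolated)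
Conditions: (CF3CO)2O/CF3CO2H (1:3), rt, 30 min; then [RuCl2(p-cymene)]2 (5 mol %), PhI(OCOCF3)2 (2.5 equiv, in portions), 70 °C; evaporate cold; then THF/pH 7 phosphate buffer, 0 °C to rt
Reagents that add atoms: [bis(trifluoroacetoxy)iodo]benzene, O=C(OI(OC(=O)C(F)(F)F)c1ccccc1)C(F)(F)F, together with the trifluoroacetic acid medium, OC(=O)C(F)(F)F (trifluoroacetate is the source of the two new ring oxygens of 8); trifluoroacetic anhydride, O=C(OC(=O)C(F)(F)F)C(F)(F)F (trifluoroacetyl groups of 6 and 7 only, lost again in the hydrolysis)
Why: Proposed new method: ketone‑directed ortho C–H oxygenation by divalent ruthenium carboxylates with a trivalent iodine oxidant is established for aryl alkyl and diaryl ketones, which is the closest known reaction type, and is extended here to aryl styryl ketones. The anhydride first turns the two outer phenols of 5 into the trifluoroacetates 6, so that no free phenol meets the oxidant and the styryl alkenes become electron‑poorer. Each ketone oxygen then binds the ruthenium trifluoroacetate formed in the medium, carboxylate‑assisted metalation gives a five‑membered ruthenacycle at the ortho carbon, PhI(OCOCF3)2 oxidises it to tetravalent ruthenium, and C–O reductive elimination releases the aryl trifluoroacetate and returns divalent ruthenium. No ring is closed and no stereocentre is formed; the two E alkenes are the thermodynamic isomers and should persist in acid. On ring A the metal should take C2–H because C6–H is wedged between the acyl and aryloxy groups, where a ruthenacycle would clash with the ether substituent, and because C2 is the more electron‑rich site (para to the ether oxygen); on ring B the two ortho sites are equivalent. Arene C–H should win over the enone β C–H because electrophilic, carboxylate‑assisted metalation favours the electron‑rich ring carbon over the electron‑poor β carbon, which also bears an aryl group and would give a crowded alkenyl–ruthenium species. Each new ortho trifluoroacetoxy group deactivates its ring against a second oxygenation, the moderate temperature is chosen to hold back acid‑induced ring closure of the aryl vinyl ketones, and the phenols stay masked until the cold buffered hydrolysis of 7, which should keep the ortho‑hydroxy enones from closing to flavanones.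

## Compound list

1 | 3'-hydroxy-4'-methoxyacetophenone | COc1ccc(C(C)=O)cc1O | starting material
2 | 4'-fluoroacetophenone | CC(=O)c1ccc(F)cc1 | starting material
3 | 1-[3-(4-acetylphenoxy)-4-methoxyphenyl]ethanone | COc1ccc(C(C)=O)cc1Oc1ccc(C(C)=O)cc1 | intermediate
4 | 4-hydroxybenzaldehyde | O=Cc1ccc(O)cc1 | starting material
5 | (2E)-3-(4-hydroxyphenyl)-1-[3-[4-[(2E)-3-(4-hydroxyphenyl)prop-2-enoyl]phenoxy]-4-methoxyphenyl]prop-2-en-1-one (2,2'-dideoxy bichalcone, free bis-phenol) | COc1ccc(C(=O)/C=C/c2ccc(O)cc2)cc1Oc1ccc(C(=O)/C=C/c2ccc(O)cc2)cc1 | intermediate
6 | bis(trifluoroacetate) of 5 (both outer phenols acylated; not isolated) | COc1ccc(C(=O)/C=C/c2ccc(OC(=O)C(F)(F)F)cc2)cc1Oc1ccc(C(=O)/C=C/c2ccc(OC(=O)C(F)(F)F)cc2)cc1 | intermediate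
7 | tetrakis(trifluoroacetate) of the target (not isolated) | COc1cc(OC(=O)C(F)(F)F)c(C(=O)/C=C/c2ccc(OC(=O)C(F)(F)F)cc2)cc1Oc1ccc(C(=O)/C=C/c2ccc(OC(=O)C(F)(F)F)cc2)c(OC(=O)C(F)(F)F)c1 | intermediate
8 | (2E)-1-[2-hydroxy-5-[3-hydroxy-4-[(2E)-3-(4-hydroxyphenyl)prop-2-enoyl]phenoxy]-4-methoxyphenyl]-3-(4-hydroxyphenyl)prop-2-en-1-one | COc1cc(O)c(C(=O)/C=C/c2ccc(O)cc2)cc1Oc1ccc(C(=O)/C=C/c2ccc(O)cc2)c(O)c1 | target

## Step count and least certain steps

Total steps: 3. Longest linear sequence: 3 steps (1 or 2, then 3, 5 and 8).

**Step 3 (key step, proposed new method).**
- What may go wrong: metalation at the enone β C–H or at C6–H instead of C2–H. Attack of trivalent iodine on an alkene, with an aryl shift. Acid‑induced Nazarov‑type ring closure of an aryl vinyl ketone onto the activated ring A at elevated temperature. Stalling after the first of the two oxygenations. Closure to a flavanone while the trifluoroacetates are being hydrolysed in residual acid.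
- Fallback (known chemistry): move the oxygenation in front of the enone construction, so that it runs on aryl methyl ketones, the substrate class for which it is established. Setting out from 3, the same [RuCl2(p-cymene)]2/PhI(OCOCF3)2 system in CF3CO2H/(CF3CO)2O should give the bis(trifluoroacetate) of the doubly ortho‑hydroxylated diketone F1. Hydrolysis on work‑up gives 1-[5-(4-acetyl-3-hydroxyphenoxy)-2-hydroxy-4-methoxyphenyl]ethanone F2. Base‑mediated double Claisen–Schmidt condensation of F2 with purchased 4-(methoxymethoxy)benzaldehyde (KOH, EtOH, rt) should then give the bis(methoxymethyl) ether of the target, F3. HCl in MeOH removes the two acetals and the route is rejoined at 8.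

**Step 2.**
- What may go wrong: slow or incomplete double condensation, because the hydroxyl group lowers the electrophilicity of the aldehyde, so that the reaction stops at the mono‑enone. Acid‑promoted self‑condensation of the diketone and conjugate addition of ethanol to the enones are also possible.
- Fallback: setting out from 3, a base‑mediated Claisen–Schmidt condensation with purchased 4-(methoxymethoxy)benzaldehyde (KOH, EtOH/H2O, rt), in which the aldehyde cannot be deactivated as a phenoxide, should give the bis(methoxymethyl) ether of the dideoxy bichalcone F4. Acetal cleavage with HCl in MeOH returns to the route at 5.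

**Step 1.**
- What may go wrong: base‑induced aldol self‑condensation of either methyl ketone in hot basic DMSO. Sluggish displacement, because a single para‑acetyl group activates the fluoride only moderately and the phenoxide is flanked by a methoxy group.
- Fallback: setting out from 1, a Chan–Lam coupling with purchased 4-acetylphenylboronic acid (Cu(OAc)2, pyridine, 4 Å molecular sieves, CH2Cl2, air, rt) forms the same C–O bond at room temperature without a strong base and arrives directly at 3. It makes no new compound.

## Further compounds

F1 | step 3 | bis(trifluoroacetate) of 1-[5-(4-acetyl-3-hydroxyphenoxy)-2-hydroxy-4-methoxyphenyl]ethanone | COc1cc(OC(=O)C(F)(F)F)c(C(C)=O)cc1Oc1ccc(C(C)=O)c(OC(=O)C(F)(F)F)c1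
F2 | step 3 | 1-[5-(4-acetyl-3-hydroxyphenoxy)-2-hydroxy-4-methoxyphenyl]ethanone | COc1cc(O)c(C(C)=O)cc1Oc1ccc(C(C)=O)c(O)c1
F3 | step 3 | bis(methoxymethyl) ether of the target (both outer phenols as methoxymethyl ethers, both alkenes E) | COc1cc(O)c(C(=O)/C=C/c2ccc(OCOC)cc2)cc1Oc1ccc(C(=O)/C=C/c2ccc(OCOC)cc2)c(O)c1
F4 | step 2 | bis(methoxymethyl) ether of 5 (both alkenes E) | COc1ccc(C(=O)/C=C/c2ccc(OCOC)cc2)cc1Oc1ccc(C(=O)/C=C/c2ccc(OCOC)cc2)cc1
F0 | step 1 | none | none
A1 | alternative 1 | (2E)-1-[4-[4-(tert-butyldimethylsilyloxy)-2-methoxyphenoxy]-2-hydroxyphenyl]-3-[4-(methoxymethoxy)phenyl]prop-2-en-1-one | COc1cc(O[Si](C)(C)C(C)(C)C)ccc1Oc1ccc(C(=O)/C=C/c2ccc(OCOC)cc2)c(O)c1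
A2 | alternative 1 | 3-[4-(tert-butyldimethylsilyloxy)-2-methoxyphenoxy]-1-methoxy-1-(trimethylsilyloxy)buta-1,3-diene | C=C(Oc1ccc(O[Si](C)(C)C(C)(C)C)cc1OC)C=C(OC)O[Si](C)(C)C
A3 | alternative 1 | (1E)-1-[4-(methoxymethoxy)phenyl]pent-1-en-4-yn-3-one | C#CC(=O)/C=C/c1ccc(OCOC)cc1
A4 | alternative 2 | bis(methoxymethyl) ether of the target with the ring A ketone replaced by its tert-butyldimethylsilyl-protected secondary carbinol (racemic, both alkenes E) | COc1cc(O)c(C(O[Si](C)(C)C(C)(C)C)/C=C/c2ccc(OCOC)cc2)cc1Oc1ccc(C(=O)/C=C/c2ccc(OCOC)cc2)c(O)c1
A5 | alternative 2 | pentacarbonyl chromium carbene (CO)5Cr=C(OAr)C(OMe)=CH2, Ar = 3-hydroxy-4-[(2E)-3-[4-(methoxymethoxy)phenyl]prop-2-enoyl]phenyl | C=C(OC)C(Oc1ccc(C(=O)/C=C/c2ccc(OCOC)cc2)c(O)c1)=[Cr](=C=O)(=C=O)(=C=O)(=C=O)=C=O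
A6 | alternative 2 | tert-butyl[[(1E)-1-[4-(methoxymethoxy)phenyl]pent-1-en-4-yn-3-yl]oxy]dimethylsilane (racemic) | C#CC(O[Si](C)(C)C(C)(C)C)/C=C/c1ccc(OCOC)cc1
A7 | alternative 3 | bis(methoxymethyl) ether of the target (both outer phenols as methoxymethyl ethers, both alkenes E) | COc1cc(O)c(C(=O)/C=C/c2ccc(OCOC)cc2)cc1Oc1ccc(C(=O)/C=C/c2ccc(OCOC)cc2)c(O)c1
A8 | alternative 3 | 5-(4-formyl-3-hydroxyphenoxy)-2-hydroxy-4-methoxybenzaldehyde | COc1cc(O)c(C=O)cc1Oc1ccc(C=O)c(O)c1
A9 | alternative 3 | 1-ethynyl-4-(methoxymethoxy)benzene | C#Cc1ccc(OCOC)cc1
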